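**Strategy.** Everything rests on disconnecting ring B at the aryl–vinyl bond C4–C4a. In the target, C4a (ring A), C4H=C3 and the C3 carboxyl form a cinnamic acid unit, the classic retron of a Mizoroki–Heck reaction. A 6-endo Heck cyclization of a ring-A aryl bromide onto a pendant 2-methylenesuccinate therefore closes ring B and installs the C3=C4 alkene in one operation. The precursor is an open-chain (R)-diarylmethyl itaconate that already carries the Z enol-ether-linked third ferulate unit. C1 comes from a rhodium-catalysed asymmetric conjugate arylation, and the cis C2 centre is set after ring closure by kinetic protonation of the ring-B ester dienolate.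

Key step: step 9

Remarks on the chemistry:
- The 1,2-dihydronaphthalene numbering of the target (C1–C4, C4a, C5–C8, C8a) is also used for open-chain precursors.
- The (1R,2R) descriptors of the target correspond to a 1,2-cis relationship between the C1 aryl group and the C2 carboxyl group, the less stable epimer, so no basic step follows the one that sets C2.
- Abbreviations in names: ArM = 3-methoxy-4-(methoxymethoxy)phenyl; ZE = (Z)-1-(tert-butoxycarbonyl)-2-ArM-ethenyl, the group carried by the ring-A oxygen at C7.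
- Assumption: compound 8 is taken as a purchased catalogue compound.

Step 1
Reactants: 1 2-bromo-5-hydroxy-4-methoxybenzaldehyde; 2 tert-butyl (triphenylphosphoranylidene)acetate
Product: 3 tert-butyl (E)-3-(2-bromo-5-hydroxy-4-methoxyphenyl)prop-2-enoate
Conditions: toluene, 80 °C
Reagents that add atoms: 2 tert-butyl (triphenylphosphoranylidene)acetate, CC(C)(C)OC(=O)C=P(c1ccccc1)(c1ccccc1)c1ccccc1
Why: Wittig olefination with a stabilized ylide tolerates the free phenol and should give the E acrylate; the bromine is already placed on the future C4a.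

Step 2
Reactants: 4 tert-butyl 2-(diethoxyphosphoryl)acetate; 5 4-acetamidobenzenesulfonyl azide
Product: 6 tert-butyl 2-diazo-2-(diethoxyphosphoryl)acetate
Conditions: DBU, MeCN, 0 °C to rt
Reagents that add atoms: 5 4-acetamidobenzenesulfonyl azide, CC(=O)Nc1ccc(cc1)S(=O)(=O)N=[N+]=[N-]
Why: Regitz diazo transfer to the doubly activated methylene of the phosphonoacetate.

Step 3
Reactants: 3 tert-butyl (E)-3-(2-bromo-5-hydroxy-4-methoxyphenyl)prop-2-enoate; 6 tert-butyl 2-diazo-2-(diethoxyphosphoryl)acetate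
Product: 7 tert-butyl 2-{4-bromo-5-[(E)-2-(tert-butoxycarbonyl)ethenyl]-2-methoxyphenoxy}-2-(diethoxyphosphoryl)acetate (racemic at the phosphonate carbon)
Conditions: Rh2(OAc)4 (2 mol %), toluene, 80 °C
Reagents that add atoms: 6 tert-butyl 2-diazo-2-(diethoxyphosphoryl)acetate, CCOP(=O)(OCC)C(=[N+]=[N-])C(=O)OC(C)(C)C
Why: Rhodium carbenoid O–H insertion into the phenol; the electrophilic acceptor/acceptor carbenoid should prefer the O–H bond over the electron-poor cinnamate alkene.

Step 4
Reactants: 7 the aryloxy phosphonoacetate from step 3; 8 3-methoxy-4-(methoxymethoxy)benzaldehyde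
Product: 9 tert-butyl (Z)-2-{4-bromo-5-[(E)-2-(tert-butoxycarbonyl)ethenyl]-2-methoxyphenoxy}-3-ArM-prop-2-enoate
Conditions: LiCl, DBU, MeCN, rt
Reagents that add atoms: 8 3-methoxy-4-(methoxymethoxy)benzaldehyde, COCOc1ccc(C=O)cc1OC
Why: Horner–Wadsworth–Emmons olefination under LiCl/DBU activation; reversible addition should favour the isomer with the new aryl group anti to the ester, which is the Z enol ether of the target, and any minor E isomer would be removed by chromatography.

Step 5
Reactants: 10 2-methoxy-4-(4,4,5,5-tetramethyl-1,3,2-dioxaborolan-2-yl)phenol; 11 chloromethyl methyl ether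
Product: 12 2-ArM-4,4,5,5-tetramethyl-1,3,2-dioxaborolane
Conditions: iPr2NEt, CH2Cl2, 0 °C to rt
Reagents that add atoms: 11 chloromethyl methyl ether, COCCl
Why: Standard O-alkylation of the phenol to an acid-labile, base-stable methoxymethyl ether that survives all later enolate and metal-catalysed steps.

Step 6
Reactants: 9 the Z enol ether cinnamate from step 4; 12 the MOM-protected aryl boronate
Product: 13 tert-butyl (3R)-3-[2-bromo-4-methoxy-5-(ZE-oxy)phenyl]-3-ArM-propanoate
Conditions: [RhCl(C2H4)2]2 (2.5 mol %), chiral diene 2,5-diphenylbicyclo[2.2.2]octa-2,5-diene (the enantiomer that delivers aryl to the Si face of the β-carbon), KOH (aq, 0.5 equiv), 1,4-dioxane, 60 °C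
Reagents that add atoms: 12 2-ArM-4,4,5,5-tetramethyl-1,3,2-dioxaborolane, COCOc1ccc(cc1OC)B1OC(C)(C)C(C)(C)O1
Why: Hayashi–Miyaura asymmetric 1,4-addition with monovalent rhodium; the ligand-controlled Si-face aryl transfer to the disubstituted tert-butyl cinnamate sets C1 as R, while the trisubstituted aryloxy acrylate and the aryl bromide should stay untouched.

Step 7
Reactants: 13 the (3R)-diarylpropanoate; 14 tert-butyl bromoacetate
Product: 16 di-tert-butyl 2-{(R)-[2-bromo-4-methoxy-5-(ZE-oxy)phenyl](ArM)methyl}butanedioate (both C2 epimers), via lithium enolate 15 (not isolated)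
Conditions: LiN(iPr)2, THF, −78 °C; then 14, −78 to −30 °C
Reagents that add atoms: 14 tert-butyl bromoacetate, CC(C)(C)OC(=O)CBr
Why: Ester enolate alkylation builds the C2–C3 bond; C2 forms without control next to two similar aryl groups, which is harmless because C2 is reset in step 10.

Step 8
Reactants: 16 the succinate diester; 17 N,N-dimethylmethyleneiminium iodide (Eschenmoser's salt)
Product: 21 di-tert-butyl 2-{(R)-[2-bromo-4-methoxy-5-(ZE-oxy)phenyl](ArM)methyl}-3-methylidenebutanedioate (both C2 epimers), via lithium enolate 18 (not isolated), via Mannich base 19 (not isolated), via ammonium iodide 20 (not isolated)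
Conditions: LiN(iPr)2, THF, −78 °C; 17, −78 °C to rt; then MeI, MeOH, rt; then NaHCO3 (aq), CH2Cl2, rt
Reagents that add atoms: 17 N,N-dimethylmethyleneiminium iodide, C=[N+](C)C.[I-]
Why: Eschenmoser methylenation: kinetic deprotonation at the less hindered C3 methylene, Mannich reaction, quaternization and mild E1cB loss of trimethylamine install the C3=C4 methylene without strong base that could move the alkene.

Step 9
Reactants: 21 the (R)-diarylmethyl itaconate
Product: 22 di-tert-butyl (1R)-1-ArM-6-methoxy-7-(ZE-oxy)-1,2-dihydronaphthalene-2,3-dicarboxylate (both C2 epimers)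
Conditions: Pd(OAc)2 (10 mol %), P(o-tol)3 (20 mol %), Ag2CO3, MeCN, 80 °C
Reagents that add atoms: none
Why: Oxidative addition of zerovalent palladium into the C4a–Br bond and bromide abstraction by silver give a cationic arylpalladium species that inserts the pendant 1,1-disubstituted acrylate with the aryl group going to the unsubstituted terminus C4, and syn β-hydride elimination of a benzylic C4–H then releases the C3=C4 alkene conjugated to ring A and to the C3 ester. The closest known reaction type is the intramolecular Mizoroki–Heck cyclization of 2-haloaryl-tethered α-substituted acrylates (Baylis–Hillman-type substrates), which close six-membered rings in the endo mode. Ring B is closed 6-endo-trig; the 5-exo alternative would put palladium on a neopentyl carbon beside a new quaternary C3 and runs against the polarization of the acrylate. No new stereocentre is created: C1 is untouched, and C2, which may equilibrate, is deliberately reset in step 10. The step needs endo over exo selectivity and β-hydride elimination toward C4 instead of C2; these are secured by the acrylate electronics, by the two benzylic C4 hydrogens (one is always syn to palladium) and by the silver base, which removes palladium hydride before it can re-add, while the position of the bromine fixes the regiochemistry on ring A.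

Step 10
Reactants: 22 the ring-closed diester as its C2 epimer mixture
Product: 24 di-tert-butyl (1R,2R)-1-ArM-6-methoxy-7-(ZE-oxy)-1,2-dihydronaphthalene-2,3-dicarboxylate (1,2-cis), via lithium dienolate 23 (not isolated)
Conditions: LiN(iPr)2, THF, −78 °C; then AcOH in THF, −78 °C
Reagents that add atoms: none
Why: Kinetic protonation of an ester dienolate: both epimers converge on the planar C2 dienolate, in which allylic 1,3-strain with the exocyclic ketene acetal and the peri C8–H hold the C1 aryl group pseudoaxial, so the proton should enter C2 anti to that aryl group and leave the C2 ester cis to it (2R).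

Step 11
Reactants: 24 the cis tri-tert-butyl ester bis-MOM ether
Product: 25 (1R,2R)-7-{[(Z)-1-carboxy-2-(4-hydroxy-3-methoxyphenyl)ethenyl]oxy}-1-(4-hydroxy-3-methoxyphenyl)-6-methoxy-1,2-dihydronaphthalene-2,3-dicarboxylic acid
Conditions: TFA/CH2Cl2 (1:2), H2O (10 equiv), 0 °C to rt
Reagents that add atoms: none
Why: Acidolysis cleaves the three tert-butyl esters and both methoxymethyl acetals in one operation, and the acid-only conditions should leave the base-labile cis C2 centre and the electron-poor Z enol ether intact.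

**Compound list**

1 | 2-bromo-5-hydroxy-4-methoxybenzaldehyde | O=Cc1cc(O)c(OC)cc1Br | starting material
2 | tert-butyl (triphenylphosphoranylidene)acetate | CC(C)(C)OC(=O)C=P(c1ccccc1)(c1ccccc1)c1ccccc1 | starting material
3 | tert-butyl (E)-3-(2-bromo-5-hydroxy-4-methoxyphenyl)prop-2-enoate | CC(C)(C)OC(=O)/C=C/c1cc(O)c(OC)cc1Br | intermediate
4 | tert-butyl 2-(diethoxyphosphoryl)acetate | CCOP(=O)(OCC)CC(=O)OC(C)(C)C | starting material
5 | 4-acetamidobenzenesulfonyl azide | CC(=O)Nc1ccc(cc1)S(=O)(=O)N=[N+]=[N-] | starting material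
6 | tert-butyl 2-diazo-2-(diethoxyphosphoryl)acetate | CCOP(=O)(OCC)C(=[N+]=[N-])C(=O)OC(C)(C)C | intermediate
7 | tert-butyl 2-{4-bromo-5-[(E)-2-(tert-butoxycarbonyl)ethenyl]-2-methoxyphenoxy}-2-(diethoxyphosphoryl)acetate | CCOP(=O)(OCC)C(Oc1cc(/C=C/C(=O)OC(C)(C)C)c(Br)cc1OC)C(=O)OC(C)(C)C | intermediate
8 | 3-methoxy-4-(methoxymethoxy)benzaldehyde | COCOc1ccc(C=O)cc1OC | starting material
9 | tert-butyl (Z)-2-{4-bromo-5-[(E)-2-(tert-butoxycarbonyl)ethenyl]-2-methoxyphenoxy}-3-ArM-prop-2-enoate | COCOc1ccc(/C=C(\Oc2cc(/C=C/C(=O)OC(C)(C)C)c(Br)cc2OC)C(=O)OC(C)(C)C)cc1OC | intermediate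
10 | 2-methoxy-4-(4,4,5,5-tetramethyl-1,3,2-dioxaborolan-2-yl)phenol | COc1cc(ccc1O)B1OC(C)(C)C(C)(C)O1 | starting material
11 | chloromethyl methyl ether | COCCl | starting material
12 | 2-ArM-4,4,5,5-tetramethyl-1,3,2-dioxaborolane | COCOc1ccc(cc1OC)B1OC(C)(C)C(C)(C)O1 | intermediate
13 | tert-butyl (3R)-3-[2-bromo-4-methoxy-5-(ZE-oxy)phenyl]-3-ArM-propanoate | COCOc1ccc(/C=C(\Oc2cc([C@H](CC(=O)OC(C)(C)C)c3ccc(OCOC)c(OC)c3)c(Br)cc2OC)C(=O)OC(C)(C)C)cc1OC | intermediate
14 | tert-butyl bromoacetate | CC(C)(C)OC(=O)CBr | starting material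
15 | lithium enolate of 13 | [Li+].COCOc1ccc(/C=C(\Oc2cc([C@H](C=C([O-])OC(C)(C)C)c3ccc(OCOC)c(OC)c3)c(Br)cc2OC)C(=O)OC(C)(C)C)cc1OC | intermediate
16 | di-tert-butyl 2-{(R)-[2-bromo-4-methoxy-5-(ZE-oxy)phenyl](ArM)methyl}butanedioate, both C2 epimers | COCOc1ccc(/C=C(\Oc2cc([C@H](C(CC(=O)OC(C)(C)C)C(=O)OC(C)(C)C)c3ccc(OCOC)c(OC)c3)c(Br)cc2OC)C(=O)OC(C)(C)C)cc1OC | intermediate
17 | N,N-dimethylmethyleneiminium iodide | C=[N+](C)C.[I-] | starting material
18 | lithium enolate of 16 at C3 | [Li+].COCOc1ccc(/C=C(\Oc2cc([C@H](C(C=C([O-])OC(C)(C)C)C(=O)OC(C)(C)C)c3ccc(OCOC)c(OC)c3)c(Br)cc2OC)C(=O)OC(C)(C)C)cc1OC | intermediate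
19 | Mannich base, the 3-[(dimethylamino)methyl] derivative of 16 | COCOc1ccc(/C=C(\Oc2cc([C@H](C(C(CN(C)C)C(=O)OC(C)(C)C)C(=O)OC(C)(C)C)c3ccc(OCOC)c(OC)c3)c(Br)cc2OC)C(=O)OC(C)(C)C)cc1OC | intermediate
20 | trimethylammonium iodide of 19 | [I-].COCOc1ccc(/C=C(\Oc2cc([C@H](C(C(C[N+](C)(C)C)C(=O)OC(C)(C)C)C(=O)OC(C)(C)C)c3ccc(OCOC)c(OC)c3)c(Br)cc2OC)C(=O)OC(C)(C)C)cc1OC | intermediate
21 | di-tert-butyl 2-{(R)-[2-bromo-4-methoxy-5-(ZE-oxy)phenyl](ArM)methyl}-3-methylidenebutanedioate, both C2 epimers | COCOc1ccc(/C=C(\Oc2cc([C@H](C(C(=C)C(=O)OC(C)(C)C)C(=O)OC(C)(C)C)c3ccc(OCOC)c(OC)c3)c(Br)cc2OC)C(=O)OC(C)(C)C)cc1OC | intermediate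
22 | di-tert-butyl (1R)-1-ArM-6-methoxy-7-(ZE-oxy)-1,2-dihydronaphthalene-2,3-dicarboxylate, both C2 epimers | COCOc1ccc(/C=C(\Oc2cc3c(cc2OC)C=C(C(=O)OC(C)(C)C)C(C(=O)OC(C)(C)C)[C@@H]3c2ccc(OCOC)c(OC)c2)C(=O)OC(C)(C)C)cc1OC | intermediate
23 | lithium dienolate of 22 at C2 | [Li+].[O-]C(OC(C)(C)C)=C1C(C(=O)OC(C)(C)C)=Cc2cc(OC)c(O/C(=C\c3ccc(OCOC)c(OC)c3)C(=O)OC(C)(C)C)cc2[C@H]1c1ccc(OCOC)c(OC)c1 | intermediate
24 | di-tert-butyl (1R,2R)-1-ArM-6-methoxy-7-(ZE-oxy)-1,2-dihydronaphthalene-2,3-dicarboxylate | COCOc1ccc(/C=C(\Oc2cc3c(cc2OC)C=C(C(=O)OC(C)(C)C)[C@H](C(=O)OC(C)(C)C)[C@@H]3c2ccc(OCOC)c(OC)c2)C(=O)OC(C)(C)C)cc1OC | intermediate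
25 | (1R,2R)-7-{[(Z)-1-carboxy-2-(4-hydroxy-3-methoxyphenyl)ethenyl]oxy}-1-(4-hydroxy-3-methoxyphenyl)-6-methoxy-1,2-dihydronaphthalene-2,3-dicarboxylic acid | COc1cc(/C=C(\Oc2cc3c(cc2OC)C=C(C(=O)O)[C@H](C(=O)O)[C@@H]3c2ccc(O)c(OC)c2)C(=O)O)ccc1O | target

**Step count.** Total: 11 steps. Longest linear sequence: 9 steps (1 → 3 → 7 → 9 → 13 → 16 → 21 → 22 → 24 → 25); steps 2 and 5 are side branches.

**Steps most likely to fail**

1. Step 9 (key Heck cyclization). The carbopalladation may go 5-exo instead of 6-endo, or palladium hydride may re-add and move the alkene, eroding C1 or aromatizing ring B. The fallback sets out from succinate 16 and comes back at 22. Compound 16 is condensed with tert-butoxybis(dimethylamino)methane (toluene, 90 °C), which reacts only at the C3 methylene, to give the enaminoester F1. Hydrolysis (aq HCl, THF) gives the hydroxymethylene ester F2. Triflation under non-chelating conditions (Tf2O, aqueous Me4NOH, toluene) gives the enol triflate F3 with the triflate trans to the C3 ester. A one-pot borylation and intramolecular Suzuki–Miyaura coupling (PdCl2(dppf), B2pin2, KOAc, 1,4-dioxane, 80 °C; then aqueous K3PO4) forms the same C4–C4a bond by reductive elimination, with no migratory insertion and hence no exo/endo question.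

2. Step 10 (kinetic protonation). The proton transfer may discriminate the two faces poorly, or the proton may go to C4. The fallback sets out from 22 and comes back at 24. The dienolate is trapped (LiN(iPr)2, then Me3SiCl, THF, −78 °C) as the silyl ketene acetal F4. F4 is protonated under reagent control with a catalytic chiral BINOL-derived N-triflyl phosphoramide and stoichiometric phenol (toluene, −78 °C), choosing the catalyst enantiomer that reinforces the substrate bias.

3. Step 6 (asymmetric conjugate arylation). Insertion into the hindered ortho-bromo cinnamate may be slow so that protodeboronation wins, or enantioface discrimination may be low. The fallback sets out from 9 (with 12) and comes back at 13. An oxidative Heck arylation with divalent palladium (Pd(OAc)2, 1,10-phenanthroline, O2, DMF, 50 °C) gives the β,β-diaryl acrylate F5 stereospecifically, with the ring-A aryl cis to the ester. A copper hydride asymmetric 1,4-reduction (Cu(OAc)2, chiral ferrocenyl bisphosphine, polymethylhydrosiloxane, tBuOH, toluene) then sets C1 by hydride delivery instead of aryl delivery; the twisted ortho-bromo aryl group differentiates the two β-substituents.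

**Further compounds**

F1 | step 9 | di-tert-butyl 2-[(dimethylamino)methylidene]-3-{(R)-[2-bromo-4-methoxy-5-(ZE-oxy)phenyl](ArM)methyl}butanedioate | COCOc1ccc(/C=C(\Oc2cc([C@H](C(C(=CN(C)C)C(=O)OC(C)(C)C)C(=O)OC(C)(C)C)c3ccc(OCOC)c(OC)c3)c(Br)cc2OC)C(=O)OC(C)(C)C)cc1OC
F2 | step 9 | di-tert-butyl 2-(hydroxymethylidene)-3-{(R)-[2-bromo-4-methoxy-5-(ZE-oxy)phenyl](ArM)methyl}butanedioate | COCOc1ccc(/C=C(\Oc2cc([C@H](C(C(=CO)C(=O)OC(C)(C)C)C(=O)OC(C)(C)C)c3ccc(OCOC)c(OC)c3)c(Br)cc2OC)C(=O)OC(C)(C)C)cc1OC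
F3 | step 9 | di-tert-butyl (E)-2-{[(trifluoromethylsulfonyl)oxy]methylidene}-3-{(R)-[2-bromo-4-methoxy-5-(ZE-oxy)phenyl](ArM)methyl}butanedioate | COCOc1ccc(/C=C(\Oc2cc([C@H](C(/C(=C\OS(=O)(=O)C(F)(F)F)C(=O)OC(C)(C)C)C(=O)OC(C)(C)C)c3ccc(OCOC)c(OC)c3)c(Br)cc2OC)C(=O)OC(C)(C)C)cc1OC
F4 | step 10 | trimethylsilyl ketene acetal of 22 at C2 | C[Si](C)(C)OC(OC(C)(C)C)=C1C(C(=O)OC(C)(C)C)=Cc2cc(OC)c(O/C(=C\c3ccc(OCOC)c(OC)c3)C(=O)OC(C)(C)C)cc2[C@H]1c1ccc(OCOC)c(OC)c1
F5 | step 6 | tert-butyl (Z)-3-[2-bromo-4-methoxy-5-(ZE-oxy)phenyl]-3-ArM-prop-2-enoate | COCOc1ccc(/C=C(\Oc2cc(/C(=C\C(=O)OC(C)(C)C)c3ccc(OCOC)c(OC)c3)c(Br)cc2OC)C(=O)OC(C)(C)C)cc1OC
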